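## Structural features

The target joins two units through one carbon. A fully substituted phloroglucinol ring (three phenols alternating with two formyl groups) is bonded through its sixth carbon to the benzylic methine C9', which also carries an isobutyl chain and the quaternary carbon C4 of a hydroazulene. The terpene part is a cyclopentane (C1–C2–C3–C4–C5) fused along C1–C5 to a cycloheptene (C1, C5=C6, C7, C8, C9, C10). C4 bears a methyl group, C7 a 2-hydroxypropan-2-yl group and C10 a methyl group. There are five stereocentres, (1R,4R,7R,10R,9'S) in these locants. C9' and C4 are directly bonded (tertiary benzylic next to all-carbon quaternary), C1 and C10 are adjacent, and C7 faces C1 across the C5=C6 bond. H1, H10 and the carbinol side chain lie on one face of the seven-membered ring, and the ring is fused on the C4-methyl face of the cyclopentane. The fragile groups are the two formyl groups flanked by phenols (hydride, base, carbenoids), the electron-rich arene, the tertiary alcohol (acid-induced elimination) and the trisubstituted alkene next to C4. The real difficulty is twofold: the C4/C9' dyad in one absolute sense, and a cycloheptene whose alkene sits exactly at C5=C6 with three ring stereocentres tied to C4. The key step uses the C5=C6 alkene flanked by sp3 C1 and C7 and bridged by C8–C9–C10. With an enol at C8=C9 this is a cyclohepta-1,4-diene, the product pattern of a cis-divinylcyclopropane rearrangement (cyclopropane C6–C7–C8, vinyl arms C5=C1 and C9=C10).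

## Logic of the disconnections

33 ⇒ 32 ⇒ 31. The three aryl O–CH3 bonds and the O–Si bond are cut last. This keeps the phenols and the tertiary alcohol masked until nothing else must be done, so all earlier intermediates are neutral and non-chelating. The forward steps need a soft nucleophile that dealkylates at methyl without acid and a fluoride desilylation that leaves the aldehydes alone.

31 ⇒ 30 ⇒ 29. The formyl carbons are traced to ester carbons. Esters make the arene fully substituted and electron-poor, and they survive carbenoids, amide bases, borohydride and radicals. The price is a hydride reduction of two hindered esters and a benzylic-selective oxidation.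

29 ⇒ 28 ⇒ 27 ⇒ 26. An oxygen is put back on C9, because the three-carbon partner of the key step delivers C9 as a carbonyl. The forward sequence must remove it by a radical path that does not touch C5=C6, and 26 must be handled mildly because C10 is then alpha to a ketone.

26 ⇒ 25. A carboxyl is put back on C8 and silyl groups on the C9 enol oxygen. The C8 carboxyl is carried as a 2-(trimethylsilyl)ethyl ester, not a methyl ester. Fluoride then cleaves the enol ether and the C8 ester and triggers decarboxylation near room temperature. Halide-mediated dealkylation at about 140 °C is avoided, since it would also attack the two hindered aryl methyl esters and endanger C10. The structures of 18 and 25 were checked against the target atom by atom and needed no other change.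

25 ⇒ 18 + 22 (key). C7–C8 and C1–C10 are cut. This removes the seven-membered ring and three stereocentres at once and leaves a cyclopentene diene and a three-carbon diazo ester. The forward step demands cyclopropanation at the (Z)-C6=C7 bond only, control of the alkene face by the catalyst, and a boat rearrangement that tolerates a cis tertiary substituent.

22 ⇒ 21 ⇒ 20 ⇒ 19. The O–Si bond, the diazo group and the ester alkyl group are cut in turn, leading to a commercial keto ester. The enol silylation must give the (Z) geometry.

18 ⇒ 17 ⇒ 14 + 16, and 16 ⇒ 15. The (Z)-C6=C7 bond is traced to an alkyne and the C5–C6 bond to an sp2–sp coupling. This avoids a (Z)-alkenyl metal reagent, and the geometry comes from syn addition of hydrogen. The forward steps need a coupling next to a quaternary centre and a semihydrogenation that stops at the diene.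

14 ⇒ 12 ⇒ 11 ⇒ 10. The C5–O triflate is traced to a ketone that can enolise only toward C1. The two aryl C–C(O) bonds are traced to C–Br and then C–H. The arene is therefore electron-rich when the C4–C9' bond is made and blocked afterwards. The carbonylation must work at bromides flanked by two methoxy groups.

10 ⇒ 9 ⇒ 8 ⇒ 7. An oxygen is put back on C3, which leads to a symmetric 1,3-dione in which C4 is not yet a stereocentre. C4 is set by catalyst-controlled reduction of one carbonyl. The C9' series is chosen at the same stage by separating diastereomers, so at most half of 7 can be used.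

7 ⇒ 4 + 5. The C4–C9' bond is cut between a stabilised benzylic cation and the dione enol. Both pieces are one step from commercial materials. The forward step must form a quaternary carbon next to a hindered benzylic centre.

4 ⇒ 1 + 2. The aryl–C9' bond is cut to an aryllithium and an aldehyde.

## Other disconnections considered

Alternative 1: The cut is through aryl–C9' and C3–C4, leading back to (Z)-1-(5-methylhex-2-en-2-yl)cyclobutan-1-ol A1 and 2,4,6-trimethoxybenzenediazonium tetrafluoroborate A2. In the forward step Ph3PAuCl and Ru(bpy)3(PF6)2 under visible light would generate a cationic aryl–gold species that activates the alkene of A1. A ring CH2 would migrate to C4 as the aryl group is delivered to C9', giving the cyclopentanone A3, which is the same compound as 10.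
- In its favour: both centres of the dyad arise in one event, and their relative configuration follows from anti addition across an alkene of defined geometry. No dione, desymmetrisation or deoxygenation is needed. On step economy for this segment it is better than the chosen plan (about three steps to A3 against five to 10).
- Against it: the step has no evident source of absolute configuration, so A3 would need resolution. The chosen plan also loses half of 7, so the two are equal on that point. A2 is electron-rich and doubly ortho-substituted, which should slow single-electron reduction and aryl transfer. Aryl delivery to the internal, isobutyl-bearing carbon of a trisubstituted alkene is the hindered mode.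
- Comparison: this alternative is open-shell gold redox chemistry where the chosen plan uses a closed-shell cation capture. It solves only the dyad and leaves the seven-membered ring to the same key step, so it is a possible replacement for steps 1–5, not a rival to the ring construction.

Alternative 2: The cut is at aryl–C9' with C9' at the ketone level, leading back to the hydroazulene carboxylic acid A4 and 3,5-dimethoxybenzyne A6, released with CsF from the silyl triflate A5. The carboxylate oxygen would add to the aryne carbon remote from the flanking methoxy group, and the aryl anion would then attack the acyl carbon to give the ortho-hydroxyaryl ketone A7.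
- In its favour: the arene arrives late, so it needs no blocking during carbenoid chemistry, and the step is metal-free and convergent. On these points it is better than the chosen plan, which spends four steps on blocking and unblocking the arene.
- Against it: A7 has no isobutyl group. C9' would have to be made from a ketone wedged between C4 and a doubly ortho-substituted aryl group, by addition of an isobutyl nucleophile and benzylic deoxygenation, with weak facial control and a risk of 1,2-shift from C4. One phenol would need methylation, and both formyl groups would have to be introduced on a ring that carries an acid-sensitive terpene. A4 itself still needs the hydroazulene with C1, C4, C7 and C10 set.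
- Comparison: the chosen plan fixes C9' before the ring system exists and relays it to C4. This alternative leaves C9' to the least controllable step. On step count after the key step it is likely longer.

Alternative 3: The cut is through C1=C2 and C5=C6, leading back to the acyclic dienyne A8. A second-generation Grubbs catalyst would start at the allylic-alcohol vinyl group, close the cyclopentene onto the alkyne and relay the carbene at C5 onto the C6 vinyl group, giving the dienol A9.
- In its favour: two rings and two alkenes form in one catalytic step, no diazo compound is used, and C7 and C10 could be set by independent acyclic methods. In ring-forming power it is better than the chosen key step (two rings against one), and the unblocked trimethoxyphenyl ring is tolerated.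
- Against it: A8 must already hold five stereocentres, including the propargylic quaternary C4 next to C9', so the hardest problem is moved, not solved. The relay carbene at C5 is fully substituted and next to C4. A9 carries an extra C1=C2 alkene conjugated with C5=C6 and a hydroxyl at C3. C1 would then have to be created by a site- and face-selective reduction of a diene, C3 would need deoxygenation, and the arene would still need its formyl groups.
- Comparison: the chosen plan sets C1, C7 and C10 in the step that makes the ring and places the alkene without a later reduction. This alternative is equal in convergence and weaker in stereochemical economy.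

Key step: step 15

Assumption: Rh2(S-PTAD)4 is taken to deliver the carbenoid to the enantioface of C6=C7 needed here, by analogy with the facial sense of this catalyst class. If the sense is reversed, Rh2(R-PTAD)4 is used with no other change.

## Route

Step 1
Reactants: 1 1,3,5-trimethoxybenzene; 2 3-methylbutanal
Product: 4 rac-3-methyl-1-(2,4,6-trimethoxyphenyl)butan-1-ol, via 2,4,6-trimethoxyphenyllithium 3 (not isolated)
Conditions: n-BuLi (1.05 equiv), TMEDA, THF, 0 °C → rt; then 2, −78 → 0 °C; aq. NH4Cl
Reagents that add atoms: none
Why: Directed ortho-lithiation between two methoxy groups, then 1,2-addition of the aryllithium to the aldehyde. The new centre is racemic and is erased in step 2.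

Step 2
Reactants: 4 rac-3-methyl-1-(2,4,6-trimethoxyphenyl)butan-1-ol; 5 2-methylcyclopentane-1,3-dione
Product: 7 rac-2-methyl-2-[3-methyl-1-(2,4,6-trimethoxyphenyl)butyl]cyclopentane-1,3-dione, via benzylic cation 6 (not isolated)
Conditions: 5 (2 equiv), TsOH·H2O (10 mol %), (CF3)2CHOH–CH2Cl2, rt
Reagents that add atoms: none
Why: Torgov-type SN1 C-alkylation of the dione enol by a benzylic cation stabilised by three methoxy groups. O-alkylation and elimination are reversible under acid, so the C-alkylated dione should accumulate. C9' is formed racemic and C4 is not yet stereogenic.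

Step 3
Reactants: 7 rac-2-methyl-2-[3-methyl-1-(2,4,6-trimethoxyphenyl)butyl]cyclopentane-1,3-dione
Product: 8 (2S,3S)-3-hydroxy-2-methyl-2-[(1R)-3-methyl-1-(2,4,6-trimethoxyphenyl)butyl]cyclopentan-1-one
Conditions: (R)-2-methyl-CBS-oxazaborolidine (0.3 equiv), BH3·SMe2 (0.7 equiv), THF, −30 °C; MeOH; chromatographic removal of the C9' epimer
Reagents that add atoms: none
Why: CBS desymmetrisation of a 2,2-disubstituted cyclopentane-1,3-dione. Hydride should add anti to the bulky side chain, and the (R)-catalyst should select the carbonyl that becomes C3, which sets C4. Each enantiomer of 7 should give one diastereomer, and 8 is the one with the target configuration at C9', so at most half of 7 is used.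

Step 4
Reactants: 8 (2S,3S)-3-hydroxy-2-methyl-2-[(1R)-3-methyl-1-(2,4,6-trimethoxyphenyl)butyl]cyclopentan-1-one
Product: 9 O-[(1S,2S)-2-methyl-2-[(1R)-3-methyl-1-(2,4,6-trimethoxyphenyl)butyl]-3-oxocyclopentyl] 1H-imidazole-1-carbothioate
Conditions: 1,1'-thiocarbonyldiimidazole (2 equiv), DMAP (0.2 equiv), ClCH2CH2Cl, 70 °C
Reagents that add atoms: 1,1'-thiocarbonyldiimidazole S=C(n1ccnc1)n1ccnc1
Why: Thioacylation of the secondary alcohol under neutral conditions (first half of a Barton–McCombie deoxygenation). No strong base is used, so retro-aldol opening of the β-hydroxy ketone is avoided.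

Step 5
Reactants: 9 O-[(1S,2S)-2-methyl-2-[(1R)-3-methyl-1-(2,4,6-trimethoxyphenyl)butyl]-3-oxocyclopentyl] 1H-imidazole-1-carbothioate
Product: 10 (2R)-2-methyl-2-[(1R)-3-methyl-1-(2,4,6-trimethoxyphenyl)butyl]cyclopentan-1-one
Conditions: (Me3Si)3SiH (1.5 equiv), AIBN (0.2 equiv), toluene, 90 °C
Reagents that add atoms: none
Why: Barton–McCombie radical deoxygenation with a tin-free hydrogen donor. Hydrogen transfer to the C3 radical should outrun β-scission, and no stereocentre is touched.

Step 6
Reactants: 10 (2R)-2-methyl-2-[(1R)-3-methyl-1-(2,4,6-trimethoxyphenyl)butyl]cyclopentan-1-one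
Product: 11 (2R)-2-[(1R)-1-(3,5-dibromo-2,4,6-trimethoxyphenyl)-3-methylbutyl]-2-methylcyclopentan-1-one
Conditions: NBS (2.1 equiv), MeCN, 0 °C → rt
Reagents that add atoms: N-bromosuccinimide O=C1CCC(=O)N1Br
Why: Twofold electrophilic aromatic bromination at the only two free, strongly activated ring positions. Without acid or radical initiation the ketone alpha position should not react.

Step 7
Reactants: 11 (2R)-2-[(1R)-1-(3,5-dibromo-2,4,6-trimethoxyphenyl)-3-methylbutyl]-2-methylcyclopentan-1-one
Product: 12 (2R)-2-[(1R)-1-[3,5-bis(methoxycarbonyl)-2,4,6-trimethoxyphenyl]-3-methylbutyl]-2-methylcyclopentan-1-one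
Conditions: Pd(OAc)2 (5 mol %), n-BuP(1-adamantyl)2 (12 mol %), CO (10 bar), MeOH, Et3N, toluene, 110 °C
Reagents that add atoms: carbon monoxide [C-]#[O+]; methanol CO
Why: Palladium-catalysed alkoxycarbonylation of aryl bromides (oxidative addition to zerovalent palladium, CO insertion, methanolysis) with a bulky electron-rich phosphine suited to ortho,ortho-disubstituted bromides. The arene is now fully substituted and deactivated.

Step 8
Reactants: 12 (2R)-2-[(1R)-1-[3,5-bis(methoxycarbonyl)-2,4,6-trimethoxyphenyl]-3-methylbutyl]-2-methylcyclopentan-1-one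
Product: 14 (5R)-5-[(1S)-1-[3,5-bis(methoxycarbonyl)-2,4,6-trimethoxyphenyl]-3-methylbutyl]-5-methylcyclopent-1-en-1-yl trifluoromethanesulfonate, via potassium enolate 13 (not isolated)
Conditions: KN(SiMe3)2 (1.2 equiv), THF, −78 °C; PhNTf2 (1.3 equiv), −78 → 0 °C
Reagents that add atoms: N-phenylbis(trifluoromethanesulfonimide) O=S(=O)(N(c1ccccc1)S(=O)(=O)C(F)(F)F)C(F)(F)F
Why: Enolate O-sulfonylation. Only C1 carries enolisable hydrogens, so the C5=C1 enol triflate is the single regioisomer, and the aryl esters have no alpha hydrogen.

Step 9
Reactants: 15 2-methylbut-3-yn-2-ol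
Product: 16 triethyl[(2-methylbut-3-yn-2-yl)oxy]silane
Conditions: Et3SiCl, imidazole, DMAP (cat.), DMF, rt
Reagents that add atoms: chlorotriethylsilane CC[Si](Cl)(CC)CC
Why: Silylation of the tertiary propargylic alcohol. Protecting before the coupling keeps the acid-sensitive dienyl carbinol from ever being free.

Step 10
Reactants: 14 (5R)-5-[(1S)-1-[3,5-bis(methoxycarbonyl)-2,4,6-trimethoxyphenyl]-3-methylbutyl]-5-methylcyclopent-1-en-1-yl trifluoromethanesulfonate; 16 triethyl[(2-methylbut-3-yn-2-yl)oxy]silane
Product: 17 dimethyl 2,4,6-trimethoxy-5-[(1S)-3-methyl-1-[(1R)-1-methyl-2-[3-methyl-3-(triethylsilyloxy)but-1-yn-1-yl]cyclopent-2-en-1-yl]butyl]benzene-1,3-dicarboxylate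
Conditions: PdCl2(PPh3)2 (5 mol %), CuI (10 mol %), i-Pr2NH, THF, rt
Reagents that add atoms: none
Why: Sonogashira coupling of a cycloalkenyl triflate with a terminal alkyne forms C5–C6. It runs at room temperature and should tolerate the neighbouring quaternary centre.

Step 11
Reactants: 17 dimethyl 2,4,6-trimethoxy-5-[(1S)-3-methyl-1-[(1R)-1-methyl-2-[3-methyl-3-(triethylsilyloxy)but-1-yn-1-yl]cyclopent-2-en-1-yl]butyl]benzene-1,3-dicarboxylate
Product: 18 dimethyl 2,4,6-trimethoxy-5-[(1S)-3-methyl-1-[(1R)-1-methyl-2-[(1Z)-3-methyl-3-(triethylsilyloxy)but-1-en-1-yl]cyclopent-2-en-1-yl]butyl]benzene-1,3-dicarboxylate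
Conditions: H2 (1 atm), Pd/CaCO3 poisoned with Pb(OAc)2, quinoline, EtOAc–hexane, rt
Reagents that add atoms: none
Why: Lindlar-type semihydrogenation adds hydrogen syn to the alkyne and fixes the (Z)-C6=C7 geometry. The poisoned catalyst should spare the trisubstituted ring alkene.

Step 12
Reactants: 19 methyl 3-oxopentanoate
Product: 20 2-(trimethylsilyl)ethyl 3-oxopentanoate
Conditions: Me3SiCH2CH2OH (1.5 equiv), DMAP (10 mol %), toluene, 110 °C, MeOH distilled off
Reagents that add atoms: 2-(trimethylsilyl)ethanol C[Si](C)(C)CCO
Why: DMAP-catalysed transesterification of a β-keto ester, driven by removal of methanol. It installs the fluoride-labile ester used in step 16.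

Step 13
Reactants: 20 2-(trimethylsilyl)ethyl 3-oxopentanoate
Product: 21 2-(trimethylsilyl)ethyl 2-diazo-3-oxopentanoate
Conditions: 4-acetamidobenzenesulfonyl azide, Et3N, MeCN, 0 °C → rt
Reagents that add atoms: 4-acetamidobenzenesulfonyl azide CC(=O)Nc1ccc(cc1)S(=O)(=O)N=[N+]=[N-]
Why: Regitz diazo transfer to an active methylene compound.

Step 14
Reactants: 21 2-(trimethylsilyl)ethyl 2-diazo-3-oxopentanoate
Product: 22 2-(trimethylsilyl)ethyl (3Z)-3-(tert-butyldimethylsilyloxy)-2-diazopent-3-enoate
Conditions: t-BuMe2SiOTf, Et3N, CH2Cl2, 0 °C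
Reagents that add atoms: tert-butyldimethylsilyl trifluoromethanesulfonate CC(C)(C)[Si](C)(C)OS(=O)(=O)C(F)(F)F
Why: Soft enolisation and O-silylation of the diazo ketone. The (Z)-enol ether (methyl cis to the silyloxy group) should form because it avoids strain against the diazo ester.

Step 15
Reactants: 18 dimethyl 2,4,6-trimethoxy-5-[(1S)-3-methyl-1-[(1R)-1-methyl-2-[(1Z)-3-methyl-3-(triethylsilyloxy)but-1-en-1-yl]cyclopent-2-en-1-yl]butyl]benzene-1,3-dicarboxylate; 22 2-(trimethylsilyl)ethyl (3Z)-3-(tert-butyldimethylsilyloxy)-2-diazopent-3-enoate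
Product: 25 hydroazulene cycloadduct (1R 4R 7S 10S 9'S; C5=C6; C7 triethylsilyloxyisopropyl; C8 2-(trimethylsilyl)ethyl ester; C9 tert-butyldimethylsilyl enol ether; arene as dimethyl diester), via rhodium carbenoid 23 (not isolated), via all-cis divinylcyclopropane 24 (not isolated)
Conditions: Rh2(S-PTAD)4 [dirhodium tetrakis((S)-(1-adamantyl)(phthalimido)acetate)] (2 mol %), 22 (3 equiv, syringe pump), hexanes–PhCF3, 0 °C → rt; then toluene, 100 °C
Reagents that add atoms: none
Why: The dirhodium tetracarboxylate converts 22 into the donor/acceptor carbenoid 23, which adds to the (Z)-C6=C7 bond of 18 with its siloxyvinyl group cis to both alkene substituents and gives the all-cis divinylcyclopropane 24; this is the tandem cyclopropanation/Cope rearrangement (formal [4+3] cycloaddition) of siloxyvinyl diazoacetates with dienes, a reaction type known for 1-vinylcycloalkenes. On warming, 24 undergoes a [3,3] shift through a boat transition state in which C6–C8 breaks as C1–C10 forms, so the seven-membered ring closes by sigmatropic expansion of the three-membered ring. C7 is set in the cyclopropanation: the chiral catalyst selects the alkene face, which fixes C7 relative to C4, and the (Z) geometry places the silyloxyisopropyl group on the cyclopropane face that carries both vinyl arms. C1 and C10 are set in the rearrangement: the ring hydrogen at C1 and the hydrogen at C10 (cis to C8 in the (Z)-enol ether) point inward in the boat, so H1, H10 and the C7 side chain end on one face and the C10 methyl on the other. With the cyclopropane chosen by the catalyst, the boat builds the new ring on the C4-methyl face of the cyclopentene, away from the C9' substituent, whereas the other cyclopropane diastereomer would have to rearrange toward that substituent and should lag behind. The step needs site selectivity for the cis-disubstituted C6=C7 bond over the trisubstituted C1=C5 bond, which rests on the steric preference of donor/acceptor carbenoids and on shielding of C1=C5 by C4; the fully substituted arene offers no C–H bond for insertion. The carbinol carbon on C7 has no hydrogen, so the homo-[1,5]-hydrogen shift of cis-alkyl vinylcyclopropanes is excluded while the hindered boat is reached thermally.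

Step 16
Reactants: 25 hydroazulene cycloadduct (C8 2-(trimethylsilyl)ethyl ester; C9 silyl enol ether)
Product: 26 hydroazulen-9-one (1R,4R,7R,10S,9'S; C8 CH2; C7 triethylsilyloxyisopropyl; arene as dimethyl diester)
Conditions: Bu4NF (4 equiv), AcOH (2 equiv), THF, 0 → 40 °C
Reagents that add atoms: none
Why: Fluoride cleaves the silyl enol ether and then the 2-(trimethylsilyl)ethyl ester by β-elimination of ethene, and the resulting β-keto acid decarboxylates. Buffering with AcOH should keep the tertiary triethylsilyl ether, the aryl methyl esters and the C10 centre intact.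

Step 17
Reactants: 26 hydroazulen-9-one
Product: 27 hydroazulen-9-ol (C9 epimers; otherwise as 26)
Conditions: NaBH4, MeOH–THF, 0 °C
Reagents that add atoms: none
Why: Borohydride reduction of the ketone; the hindered aryl esters should not react. The C9 configuration is irrelevant because the oxygen is removed.

Step 18
Reactants: 27 hydroazulen-9-ol
Product: 28 O-(hydroazulen-9-yl) 1H-imidazole-1-carbothioate (C9 epimers)
Conditions: 1,1'-thiocarbonyldiimidazole (2 equiv), DMAP (0.2 equiv), ClCH2CH2Cl, 70 °C
Reagents that add atoms: 1,1'-thiocarbonyldiimidazole S=C(n1ccnc1)n1ccnc1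
Why: Thioacylation of the secondary alcohol for Barton–McCombie deoxygenation, under neutral conditions.

Step 19
Reactants: 28 O-(hydroazulen-9-yl) 1H-imidazole-1-carbothioate
Product: 29 hydroazulene diester (1R,4R,7R,10R,9'S; C8 and C9 CH2; C7 triethylsilyloxyisopropyl)
Conditions: (Me3Si)3SiH (1.5 equiv), AIBN (0.2 equiv), toluene, 90 °C
Reagents that add atoms: none
Why: Barton–McCombie radical deoxygenation. The C9 radical can reach C5=C6 only through a four-membered or 5-endo closure, so simple reduction should dominate.

Step 20
Reactants: 29 hydroazulene diester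
Product: 30 hydroazulene bis(hydroxymethyl)arene (diol; otherwise as 29)
Conditions: LiAlH4, THF, 0 °C; aq. potassium sodium tartrate
Reagents that add atoms: none
Why: Hydride reduction of both aryl esters. The small hydride reaches the hindered carbonyl groups, and the neutral work-up protects the electron-rich benzylic alcohols.

Step 21
Reactants: 30 hydroazulene bis(hydroxymethyl)arene
Product: 31 hydroazulene dialdehyde (2,4,6-trimethoxy-3,5-diformylphenyl; C7 triethylsilyloxyisopropyl)
Conditions: MnO2 (activated, 20 equiv), CH2Cl2, rt
Reagents that add atoms: none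
Why: Benzylic-selective oxidation with MnO2 under neutral conditions; no other oxidisable alcohol is free.

Step 22
Reactants: 31 hydroazulene dialdehyde
Product: 32 hydroazulene dialdehyde with free tertiary alcohol (trimethyl ether of the target)
Conditions: Bu4NF, THF, rt → 40 °C
Reagents that add atoms: none
Why: Fluoride desilylation of the tertiary triethylsilyl ether; it needs no acid, so the tertiary alcohol cannot ionise.

Step 23
Reactants: 32 hydroazulene dialdehyde with free tertiary alcohol
Product: 33 target (1R,4R,7R,10R,9'S)
Conditions: NaSEt (12 equiv), DMF, 110 °C; aq. HCl to pH 4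
Reagents that add atoms: none
Why: Thiolate SN2 demethylation of aryl methyl ethers. Each methoxy group is ortho to a formyl group, which stabilises the departing phenoxide, and the acid-free conditions spare the tertiary alcohol and the alkene.

## Compound list

1 | 1,3,5-trimethoxybenzene | COc1cc(OC)cc(OC)c1 | starting material
2 | 3-methylbutanal | CC(C)CC=O | starting material
3 | 2,4,6-trimethoxyphenyllithium | [Li]c1c(OC)cc(OC)cc1OC | intermediate (not isolated)
4 | rac-3-methyl-1-(2,4,6-trimethoxyphenyl)butan-1-ol | CC(C)CC(O)c1c(OC)cc(OC)cc1OC | intermediate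
5 | 2-methylcyclopentane-1,3-dione | CC1C(=O)CCC1=O | starting material
6 | 3-methyl-1-(2,4,6-trimethoxyphenyl)butan-1-ylium (benzylic cation) | CC(C)C[CH+]c1c(OC)cc(OC)cc1OC | intermediate (not isolated)
7 | rac-2-methyl-2-[3-methyl-1-(2,4,6-trimethoxyphenyl)butyl]cyclopentane-1,3-dione | CC(C)CC(c1c(OC)cc(OC)cc1OC)C1(C)C(=O)CCC1=O | intermediate
8 | (2S,3S)-3-hydroxy-2-methyl-2-[(1R)-3-methyl-1-(2,4,6-trimethoxyphenyl)butyl]cyclopentan-1-one | CC(C)C[C@H](c1c(OC)cc(OC)cc1OC)[C@@]1(C)[C@@H](O)CCC1=O | intermediate
9 | O-[(1S,2S)-2-methyl-2-[(1R)-3-methyl-1-(2,4,6-trimethoxyphenyl)butyl]-3-oxocyclopentyl] 1H-imidazole-1-carbothioate | CC(C)C[C@H](c1c(OC)cc(OC)cc1OC)[C@@]1(C)[C@@H](OC(=S)n2ccnc2)CCC1=O | intermediate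
10 | (2R)-2-methyl-2-[(1R)-3-methyl-1-(2,4,6-trimethoxyphenyl)butyl]cyclopentan-1-one | CC(C)C[C@H](c1c(OC)cc(OC)cc1OC)[C@@]1(C)CCCC1=O | intermediate
11 | (2R)-2-[(1R)-1-(3,5-dibromo-2,4,6-trimethoxyphenyl)-3-methylbutyl]-2-methylcyclopentan-1-one | CC(C)C[C@H](c1c(OC)c(Br)c(OC)c(Br)c1OC)[C@@]1(C)CCCC1=O | intermediate
12 | (2R)-2-[(1R)-1-[3,5-bis(methoxycarbonyl)-2,4,6-trimethoxyphenyl]-3-methylbutyl]-2-methylcyclopentan-1-one | CC(C)C[C@H](c1c(OC)c(C(=O)OC)c(OC)c(C(=O)OC)c1OC)[C@@]1(C)CCCC1=O | intermediate
13 | potassium enolate of 12 (enolate toward C1) | CC(C)C[C@H](c1c(OC)c(C(=O)OC)c(OC)c(C(=O)OC)c1OC)[C@@]1(C)CCC=C1[O-].[K+] | intermediate (not isolated)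
14 | (5R)-5-[(1S)-1-[3,5-bis(methoxycarbonyl)-2,4,6-trimethoxyphenyl]-3-methylbutyl]-5-methylcyclopent-1-en-1-yl trifluoromethanesulfonate | CC(C)C[C@H](c1c(OC)c(C(=O)OC)c(OC)c(C(=O)OC)c1OC)[C@@]1(C)CCC=C1OS(=O)(=O)C(F)(F)F | intermediate
15 | 2-methylbut-3-yn-2-ol | CC(C)(O)C#C | starting material
16 | triethyl[(2-methylbut-3-yn-2-yl)oxy]silane | CC(C)(C#C)O[Si](CC)(CC)CC | intermediate
17 | dimethyl 2,4,6-trimethoxy-5-[(1S)-3-methyl-1-[(1R)-1-methyl-2-[3-methyl-3-(triethylsilyloxy)but-1-yn-1-yl]cyclopent-2-en-1-yl]butyl]benzene-1,3-dicarboxylate | CC(C)C[C@H](c1c(OC)c(C(=O)OC)c(OC)c(C(=O)OC)c1OC)[C@@]1(C)CCC=C1C#CC(C)(C)O[Si](CC)(CC)CC | intermediate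
18 | dimethyl 2,4,6-trimethoxy-5-[(1S)-3-methyl-1-[(1R)-1-methyl-2-[(1Z)-3-methyl-3-(triethylsilyloxy)but-1-en-1-yl]cyclopent-2-en-1-yl]butyl]benzene-1,3-dicarboxylate | CC(C)C[C@H](c1c(OC)c(C(=O)OC)c(OC)c(C(=O)OC)c1OC)[C@@]1(C)CCC=C1/C=C\C(C)(C)O[Si](CC)(CC)CC | intermediate
19 | methyl 3-oxopentanoate | CCC(=O)CC(=O)OC | starting material
20 | 2-(trimethylsilyl)ethyl 3-oxopentanoate | CCC(=O)CC(=O)OCC[Si](C)(C)C | intermediate
21 | 2-(trimethylsilyl)ethyl 2-diazo-3-oxopentanoate | CCC(=O)C(=[N+]=[N-])C(=O)OCC[Si](C)(C)C | intermediate
22 | 2-(trimethylsilyl)ethyl (3Z)-3-(tert-butyldimethylsilyloxy)-2-diazopent-3-enoate | C[Si](C)(C)CCOC(=O)C(=[N+]=[N-])/C(O[Si](C)(C)C(C)(C)C)=C/C | intermediate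
23 | rhodium carbenoid from 22 (carbene carbon on rhodium; carboxylate ligands and second rhodium not drawn) | C[Si](C)(C)CCOC(=O)C(=[Rh])/C(O[Si](C)(C)C(C)(C)C)=C/C | intermediate (not isolated)
24 | all-cis divinylcyclopropane (cyclopropane C6–C7–C8; C6 cyclopentenyl, C7 triethylsilyloxyisopropyl, C8 siloxyvinyl cis to both; C8 ester trans) | CC(C)C[C@H](c1c(OC)c(C(=O)OC)c(OC)c(C(=O)OC)c1OC)[C@@]1(C)CCC=C1[C@@H]2[C@H](C(C)(C)O[Si](CC)(CC)CC)[C@]2(C(=O)OCC[Si](C)(C)C)/C(O[Si](C)(C)C(C)(C)C)=C/C | intermediate (not isolated)
25 | hydroazulene cycloadduct, (1R,4R,7S,10S,9'S): C5=C6; C7 triethylsilyloxyisopropyl; C8 2-(trimethylsilyl)ethyl ester; C8=C9 tert-butyldimethylsilyl enol ether; arene as dimethyl diester | CC(C)C[C@H](c1c(OC)c(C(=O)OC)c(OC)c(C(=O)OC)c1OC)[C@@]1(C)CC[C@H]2C1=C[C@H](C(C)(C)O[Si](CC)(CC)CC)C(C(=O)OCC[Si](C)(C)C)=C(O[Si](C)(C)C(C)(C)C)[C@H]2C | intermediate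
26 | hydroazulen-9-one, (1R,4R,7R,10S,9'S): C8 CH2; C7 triethylsilyloxyisopropyl; arene as dimethyl diester | CC(C)C[C@H](c1c(OC)c(C(=O)OC)c(OC)c(C(=O)OC)c1OC)[C@@]1(C)CC[C@H]2C1=C[C@H](C(C)(C)O[Si](CC)(CC)CC)CC(=O)[C@H]2C | intermediate
27 | hydroazulen-9-ol (C9 epimers; other centres as in 26) | CC(C)C[C@H](c1c(OC)c(C(=O)OC)c(OC)c(C(=O)OC)c1OC)[C@@]1(C)CC[C@H]2C1=C[C@H](C(C)(C)O[Si](CC)(CC)CC)CC(O)[C@H]2C | intermediate
28 | O-(hydroazulen-9-yl) 1H-imidazole-1-carbothioate (C9 epimers) | CC(C)C[C@H](c1c(OC)c(C(=O)OC)c(OC)c(C(=O)OC)c1OC)[C@@]1(C)CC[C@H]2C1=C[C@H](C(C)(C)O[Si](CC)(CC)CC)CC(OC(=S)n3ccnc3)[C@H]2C | intermediate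
29 | hydroazulene diester, (1R,4R,7R,10R,9'S): C8 and C9 CH2; C7 triethylsilyloxyisopropyl | CC(C)C[C@H](c1c(OC)c(C(=O)OC)c(OC)c(C(=O)OC)c1OC)[C@@]1(C)CC[C@H]2C1=C[C@H](C(C)(C)O[Si](CC)(CC)CC)CC[C@H]2C | intermediate
30 | hydroazulene with 3,5-bis(hydroxymethyl)-2,4,6-trimethoxyphenyl group (configuration as 29) | CC(C)C[C@H](c1c(OC)c(CO)c(OC)c(CO)c1OC)[C@@]1(C)CC[C@H]2C1=C[C@H](C(C)(C)O[Si](CC)(CC)CC)CC[C@H]2C | intermediate
31 | hydroazulene with 3,5-diformyl-2,4,6-trimethoxyphenyl group; C7 triethylsilyloxyisopropyl | CC(C)C[C@H](c1c(OC)c(C=O)c(OC)c(C=O)c1OC)[C@@]1(C)CC[C@H]2C1=C[C@H](C(C)(C)O[Si](CC)(CC)CC)CC[C@H]2C | intermediate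
32 | tri-O-methyl ether of the target (free tertiary alcohol) | CC(C)C[C@H](c1c(OC)c(C=O)c(OC)c(C=O)c1OC)[C@@]1(C)CC[C@H]2C1=C[C@H](C(C)(C)O)CC[C@H]2C | intermediate
33 | target, (1R,4R,7R,10R,9'S)-hydroazulene with 3,5-diformyl-2,4,6-trihydroxyphenyl group at C9' | CC(C)C[C@H](c1c(O)c(C=O)c(O)c(C=O)c1O)[C@@]1(C)CC[C@H]2C1=C[C@H](C(C)(C)O)CC[C@H]2C | target

## Step count and least certain steps

Total: 23 steps. Longest linear sequence: 19 steps (steps 1–8, 10, 11, 15–23).

**Step 15 (key).** Carbenoid transfer may be slow or misdirected (attack at C1=C5, or allylic C–H functionalisation at C2), because C6=C7 lies between C4 and the silyloxyisopropyl group. The boat rearrangement may stall under the cis tertiary substituent, and the catalyst may fail to override the substrate in choosing the alkene face. The fallback moves the carbenoid step to a small achiral alkene and makes C5–C6 afterwards. It sets out from 16: rhodium-catalysed trans-hydroboration (pinacolborane, [Rh(cod)Cl]2, P(i-Pr)3, Et3N) would give the (Z)-alkenylboronate F1. Cyclopropanation of F1 with 22 under Rh2(PTAD)4 (enantiomer chosen for the drawn product) would give the cyclopropylboronate F2 with the vinyl group cis to both substituents. Suzuki–Miyaura coupling of F2 with 14 (Pd(OAc)2, SPhos, K3PO4, toluene) would proceed with retention and give 24, which rearranges on heating. The fallback comes back to the route at 25.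

**Step 2.** Capture of the cation at the fully substituted dione carbon may be too slow against O-alkylation, elimination and self-alkylation of the arene. The fallback builds the same bond by conjugate addition and sets out from 1. Vilsmeier formylation (POCl3, DMF) gives 2,4,6-trimethoxybenzaldehyde F3. Knoevenagel condensation with cyclopentane-1,3-dione gives the arylidene dione F4. Copper-catalysed addition of i-BuMgBr (CuI) gives 2-[3-methyl-1-(2,4,6-trimethoxyphenyl)butyl]cyclopentane-1,3-dione F5. C-methylation (MeI, NaOH, water) comes back to the route at 7.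

**Step 3.** Discrimination between the two carbonyl groups by the catalyst may be overridden by the side-chain stereocentre, so that the wanted diastereomer forms slowly or impure. The fallback is a classical resolution and sets out from 7. Unselective mono-reduction (NaBH4, −78 °C) is followed by esterification of the alcohol mixture with (S)-O-acetylmandelic acid (DCC, DMAP). The ester of 8, the O-acetylmandelate F6, is separated from its diastereomers by chromatography or crystallisation. Methanolysis (K2CO3, MeOH) comes back to the route at 8.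

**Step 7.** Oxidative addition at bromides flanked by two methoxy groups may be sluggish, and hydrodebromination may compete with the second carbonylation. The fallback introduces the carbons electrophilically and sets out from 10. Twofold Rieche formylation (Cl2CHOMe, TiCl4, −20 °C) gives the dialdehyde F7. Pinnick oxidation (NaClO2, NaH2PO4, 2-methyl-2-butene) gives the diacid F8. Esterification (MeI, K2CO3, DMF) comes back to the route at 12.

**Step 23.** Dealkylation may stop after the first or second phenoxide has formed, and reversible thiolate addition to the formyl groups may slow it further. The fallback uses chelation-assisted Lewis acid cleavage while the tertiary alcohol is still silylated, and sets out from 31. BCl3 with Bu4NI (CH2Cl2, −78 → 0 °C) cleaves the three methyl ethers, each ortho to a formyl group, and gives the silyl-protected triphenol F9. Bu4NF then comes back to the route at 33.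

## Further compounds

F1 | step 15 | 4,4,5,5-tetramethyl-2-[(1Z)-3-methyl-3-(triethylsilyloxy)but-1-en-1-yl]-1,3,2-dioxaborolane | CC1(C)OB(/C=C\C(C)(C)O[Si](CC)(CC)CC)OC1(C)C
F2 | step 15 | all-cis cyclopropylboronate (boron on C6; C7 triethylsilyloxyisopropyl; C8 siloxyvinyl and 2-(trimethylsilyl)ethyl ester) | CC1(C)OB(OC1(C)C)[C@@H]1[C@H](C(C)(C)O[Si](CC)(CC)CC)[C@]1(C(=O)OCC[Si](C)(C)C)/C(O[Si](C)(C)C(C)(C)C)=C/C
F3 | step 2 | 2,4,6-trimethoxybenzaldehyde | COc1cc(OC)c(C=O)c(OC)c1
F4 | step 2 | 2-(2,4,6-trimethoxybenzylidene)cyclopentane-1,3-dione | COc1cc(OC)c(C=C2C(=O)CCC2=O)c(OC)c1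
F5 | step 2 | rac-2-[3-methyl-1-(2,4,6-trimethoxyphenyl)butyl]cyclopentane-1,3-dione | CC(C)CC(c1c(OC)cc(OC)cc1OC)C1C(=O)CCC1=O
F6 | step 3 | (S)-O-acetylmandelate of 8 | CC(C)C[C@H](c1c(OC)cc(OC)cc1OC)[C@@]1(C)[C@@H](OC(=O)[C@@H](OC(C)=O)c2ccccc2)CCC1=O
F7 | step 7 | (2R)-2-[(1R)-1-(3,5-diformyl-2,4,6-trimethoxyphenyl)-3-methylbutyl]-2-methylcyclopentan-1-one | CC(C)C[C@H](c1c(OC)c(C=O)c(OC)c(C=O)c1OC)[C@@]1(C)CCCC1=O
F8 | step 7 | 2,4,6-trimethoxy-5-[(1R)-3-methyl-1-[(1R)-1-methyl-2-oxocyclopentyl]butyl]benzene-1,3-dicarboxylic acid | CC(C)C[C@H](c1c(OC)c(C(=O)O)c(OC)c(C(=O)O)c1OC)[C@@]1(C)CCCC1=O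
F9 | step 23 | triethylsilyl ether of the target (silyl group on the tertiary alcohol) | CC(C)C[C@H](c1c(O)c(C=O)c(O)c(C=O)c1O)[C@@]1(C)CC[C@H]2C1=C[C@H](C(C)(C)O[Si](CC)(CC)CC)CC[C@H]2C
A1 | alternative 1 | (Z)-1-(5-methylhex-2-en-2-yl)cyclobutan-1-ol | CC(C)C/C=C(/C)C1(O)CCC1
A2 | alternative 1 | 2,4,6-trimethoxybenzenediazonium tetrafluoroborate | COc1cc(OC)c([N+]#N)c(OC)c1.F[B-](F)(F)F
A3 | alternative 1 | 2-methyl-2-[1-(2,4,6-trimethoxyphenyl)-3-methylbutyl]cyclopentanone (same as 10) | CC(C)C[C@H](c1c(OC)cc(OC)cc1OC)[C@@]1(C)CCCC1=O
A4 | alternative 2 | hydroazulene-4-carboxylic acid with C7 tert-butyldimethylsilyloxyisopropyl group | OC(=O)[C@@]1(C)CC[C@H]2C1=C[C@H](C(C)(C)O[Si](C)(C)C(C)(C)C)CC[C@H]2C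
A5 | alternative 2 | 3,5-dimethoxy-2-(trimethylsilyl)phenyl trifluoromethanesulfonate | COc1cc(OC)c([Si](C)(C)C)c(OS(=O)(=O)C(F)(F)F)c1
A6 | alternative 2 | 3,5-dimethoxybenzyne | COC1=CC(OC)=CC#C1
A7 | alternative 2 | 2-hydroxy-4,6-dimethoxyphenyl ketone at C9' | O=C(c1c(O)cc(OC)cc1OC)[C@@]1(C)CC[C@H]2C1=C[C@H](C(C)(C)O[Si](C)(C)C(C)(C)C)CC[C@H]2C
A8 | alternative 3 | acyclic dienyne (C3 allylic alcohol with vinyl group, C1≡C5 alkyne, C6 vinyl group on C7) | CC(C)C[C@H](c1c(OC)cc(OC)cc1OC)[C@@](C)([C@@H](O)C=C)C#C[C@H](C)CC[C@H](C=C)C(C)(C)O[Si](CC)(CC)CC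
A9 | alternative 3 | hydroazulene dienol with C1=C2 and C5=C6 | CC(C)C[C@H](c1c(OC)cc(OC)cc1OC)[C@@]1(C)[C@@H](O)C=C2C1=C[C@H](C(C)(C)O[Si](CC)(CC)CC)CC[C@H]2C
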